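Cuts: the three ArC–CH2 bridges are cut one after another from the ring-A end, each into a phenol Mannich base (an o-quinone methide precursor) and a C–H nucleophile; ring A (the butanoylfilicinic acid ring) is then cut at C5–C6, between the enolic carbon next to the CMe2 carbon and the carbon that carries the bridge, and last at C2–C3.
Enabling feature: read around ring A, C3–C4(Me2)–C5 is a dimethylmalonyl unit spliced onto the central carbon (C2) and one methyl carbon (C6) of heptane-2,4-dione, so the acyclic precursor 15 is a triacylmethane ester whose only primary α-carbon becomes C6 and whose ester carbon becomes C5; the quaternary C4 is bought with the malonate and not made by C-methylation of a phenol.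
Forward: rings B, C and D come from phloroglucinol and 2-methylphloroglucinol by Friedel–Crafts butanoylation; the D–C and C–B bridges are built outward from ring D (one free position) by two rounds of aminomethylation and o-quinone methide arylation, so each oligomer has exactly one free ring C–H.
Ring A arises last: the dianion of 15 closes it by Dieckmann condensation and, in the same flask after buffering, its single acidic ring C–H traps the o-quinone methide from the trimer Mannich base, which completes the A–B bridge and the target.
Stereochemistry: the target has no stereocentre and no configurational double bond; only regiochemistry has to be controlled (single free positions; methyl before methylene in the dianion).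

Key step: step 7

Remark: ring A and the acyclic tricarbonyl compounds are drawn as single tautomers of rapidly equilibrating keto–enol mixtures; the target is taken in the tautomeric form of its SMILES.

Step 1
Reactants: 1 phloroglucinol (benzene-1,3,5-triol); 2 butanoyl chloride
Product: 3 1-(2,4,6-trihydroxyphenyl)butan-1-one (butanoylphloroglucinol, the building block of rings B and C)
Conditions: AlCl3 (3.5 equiv), PhNO2, 60 °C; then ice, aq. HCl
Reagents that add atoms: none
Why: Friedel–Crafts C-acylation of the symmetric triphenol should stop at the mono-ketone because the chelated acyl group deactivates the ring towards a second acylation.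

Step 2
Reactants: 4 2-methylphloroglucinol (2-methylbenzene-1,3,5-triol); 2 butanoyl chloride
Product: 5 1-(2,4,6-trihydroxy-3-methylphenyl)butan-1-one (building block of ring D)
Conditions: AlCl3 (3.5 equiv), PhNO2, 60 °C; then ice, aq. HCl
Reagents that add atoms: none
Why: Friedel–Crafts C-acylation, in which the two free ring positions of 4 are equivalent, so only one ketone can form and it keeps a single free ring position.

Step 3
Reactants: 5 1-(2,4,6-trihydroxy-3-methylphenyl)butan-1-one; 6 dimethyl(methylidene)ammonium iodide; 3 1-(2,4,6-trihydroxyphenyl)butan-1-one (3 equiv, excess recovered)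
Product: 8 1-{3-[(3-butanoyl-2,4,6-trihydroxyphenyl)methyl]-2,4,6-trihydroxy-5-methylphenyl}butan-1-one (rings D–C dimer, one free position on ring C), via ring-D Mannich base 7 (not isolated)
Conditions: 6 (1.05 equiv), sodium acetate (1.1 equiv), MeCN, 0 °C → rt; then 3 (3 equiv), 1,4-dioxane, 90 °C
Reagents that add atoms: none
Why: Mannich aminomethylation can occur only at the single free ring carbon of 5, and on heating the Mannich base 7 should lose dimethylamine to an o-quinone methide that is captured at carbon by the excess of 3 (Michael-type arylation), the excess suppressing a second alkylation of the product.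

Step 4
Reactants: 8 rings D–C dimer; 6 dimethyl(methylidene)ammonium iodide; 3 1-(2,4,6-trihydroxyphenyl)butan-1-one (3 equiv, excess recovered)
Product: 10 rings D–C–B trimer (ring D: 3-methyl-5-butanoyl-2,4,6-trihydroxyphenyl; ring C: butanoylphloroglucinol bridged by CH2 at both former free positions; ring B: butanoylphloroglucinol bridged at one position, the other still C–H), via dimer Mannich base 9 (not isolated)
Conditions: 6 (1.05 equiv), sodium acetate (1.1 equiv), MeCN, 0 °C → rt; then 3 (3 equiv), 1,4-dioxane, 90 °C
Reagents that add atoms: none
Why: the same Mannich and o-quinone methide arylation sequence, in which 8 has one free position (on ring C) so 9 is a single compound, and the weakly acidic acetate buffer should keep the existing bridge from exchanging while excess 3 intercepts the o-quinone methide once.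

Step 5
Reactants: 11 dimethyl 2,2-dimethylpropanedioate (dimethyl dimethylmalonate)
Product: 12 3-methoxy-2,2-dimethyl-3-oxopropanoic acid
Conditions: KOH (1.0 equiv), MeOH, rt; then aq. HCl
Reagents that add atoms: potassium hydroxide, [K+].[OH-]
Why: saponification of one ester of a symmetric hindered diester should stop at the half-ester because the carboxylate formed repels hydroxide from the neighbouring neopentyl-type ester.

Step 6
Reactants: 12 3-methoxy-2,2-dimethyl-3-oxopropanoic acid; 13 heptane-2,4-dione
Product: 15 methyl 4-acetyl-2,2-dimethyl-3,5-dioxooctanoate (triacylmethane ester), via acid chloride 14 (not isolated)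
Conditions: (COCl)2 (1.2 equiv), DMF (cat.), CH2Cl2, 0 °C → rt, evaporate; then 13, MgCl2 (1.1 equiv), pyridine (2.2 equiv), CH2Cl2, 0 °C → rt; aq. HCl
Reagents that add atoms: oxalyl chloride, O=C(Cl)C(Cl)=O (supplies the chlorine of intermediate 14; none of its atoms remains in 15)
Why: the acid chloride 14, which has no α-hydrogen and so cannot form a ketene, should C-acylate the magnesium chelate of the β-diketone at its central carbon (soft-enolisation Claisen-type acylation) to give the triacylmethane.

Step 7
Reactants: 15 methyl 4-acetyl-2,2-dimethyl-3,5-dioxooctanoate (1.5-fold excess); 10 rings D–C–B trimer; 6 dimethyl(methylidene)ammonium iodide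
Product: 18 the target (ring A = 2-butanoyl-3,5-dihydroxy-4,4-dimethylcyclohexa-2,5-dien-1-one joined at C6 through CH2 to ring B of the trimer), via butanoylfilicinic acid 16 (not isolated), via trimer Mannich base 17 (not isolated)
Conditions: 15 added to LiN(i-Pr)2 (3.3 equiv), THF, −78 → 0 °C; AcOH (3.5 equiv), −20 °C; then 10 premixed with 6 (1.05 equiv) and sodium acetate (1.1 equiv) in MeCN (rt, 2 h) is added; 60 °C
Reagents that add atoms: none
Why: LiN(i-Pr)2 first removes the C-4 proton of 15 and then, kinetically, a proton of the acetyl methyl group, and the terminal carbanion of the resulting 1,3-dianion adds to the ester carbonyl and expels methoxide, which closes ring A at the bond between the former ester carbon (the enolic carbon next to the CMe2 carbon) and the former methyl carbon (the ring carbon that will carry the bridge). The closest known reaction type is the Dieckmann (intramolecular Claisen) condensation of a keto ester through the terminal carbon of a 1,3-dicarbonyl dianion, here telescoped with the Mannich-base (o-quinone methide) alkylation of the cyclic 1,3-dione that it forms. The one ring is closed in the 6-(enolendo)-exo-trig mode, and no stereocentre is created. The step needs closure through the acetyl CH3 and not through the butanoyl CH2 (which would give the 2-acetyl-6-ethyl isomer of 16); the substrate secures this because the CH3 is its only primary α-carbon, the one a hindered amide base deprotonates fastest and whose carbanion attacks the neopentyl-type ester with least hindrance, while C-4 is already tied up as the delocalised enolate and the ester is the only electrophile within reach of a six-membered transition state. After buffering with AcOH, 16 offers a single C–H between two ring carbonyls as the only carbon nucleophile in the flask, and the o-quinone methide released from 17 on warming has no free ring position of its own, so the last bridge can form only between ring A and ring B. Because the strong base is consumed before the phenolic trimer is added, base-induced exchange of the existing methylene bridges is avoided.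

Compound list
1 | phloroglucinol (benzene-1,3,5-triol) | Oc1cc(O)cc(O)c1 | starting material
2 | butanoyl chloride | CCCC(Cl)=O | starting material
3 | 1-(2,4,6-trihydroxyphenyl)butan-1-one | CCCC(=O)c1c(O)cc(O)cc1O | intermediate
4 | 2-methylbenzene-1,3,5-triol (2-methylphloroglucinol) | Cc1c(O)cc(O)cc1O | starting material
5 | 1-(2,4,6-trihydroxy-3-methylphenyl)butan-1-one | CCCC(=O)c1c(O)cc(O)c(C)c1O | intermediate
6 | dimethyl(methylidene)ammonium iodide | C=[N+](C)C.[I-] | starting material
7 | 1-{3-[(dimethylamino)methyl]-2,4,6-trihydroxy-5-methylphenyl}butan-1-one (ring-D Mannich base) | CCCC(=O)c1c(O)c(C)c(O)c(CN(C)C)c1O | intermediate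
8 | 1-{3-[(3-butanoyl-2,4,6-trihydroxyphenyl)methyl]-2,4,6-trihydroxy-5-methylphenyl}butan-1-one (rings D–C dimer) | CCCC(=O)c1c(O)c(C)c(O)c(Cc2c(O)cc(O)c(C(=O)CCC)c2O)c1O | intermediate
9 | Mannich base of 8, CH2NMe2 at the free position of ring C | CCCC(=O)c1c(O)c(C)c(O)c(Cc2c(O)c(CN(C)C)c(O)c(C(=O)CCC)c2O)c1O | intermediate
10 | rings D–C–B trimer, one free C–H on ring B | CCCC(=O)c1c(O)c(C)c(O)c(Cc2c(O)c(Cc3c(O)cc(O)c(C(=O)CCC)c3O)c(O)c(C(=O)CCC)c2O)c1O | intermediate
11 | dimethyl 2,2-dimethylpropanedioate | COC(=O)C(C)(C)C(=O)OC | starting material
12 | 3-methoxy-2,2-dimethyl-3-oxopropanoic acid | COC(=O)C(C)(C)C(O)=O | intermediate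
13 | heptane-2,4-dione | CCCC(=O)CC(C)=O | starting material
14 | methyl 3-chloro-2,2-dimethyl-3-oxopropanoate | COC(=O)C(C)(C)C(Cl)=O | intermediate
15 | methyl 4-acetyl-2,2-dimethyl-3,5-dioxooctanoate | CCCC(=O)C(C(C)=O)C(=O)C(C)(C)C(=O)OC | intermediate
16 | 2-butanoyl-3,5-dihydroxy-4,4-dimethylcyclohexa-2,5-dien-1-one (butanoylfilicinic acid, ring A) | CCCC(=O)C1=C(O)C(C)(C)C(O)=CC1=O | intermediate
17 | Mannich base of 10, CH2NMe2 at the free position of ring B | CCCC(=O)c1c(O)c(C)c(O)c(Cc2c(O)c(Cc3c(O)c(CN(C)C)c(O)c(C(=O)CCC)c3O)c(O)c(C(=O)CCC)c2O)c1O | intermediate
18 | target, rings A–B–C–D tetramer (CNP0246352.0) | CCCC(=O)C1=C(O)C(C)(C)C(O)=C(Cc2c(O)c(Cc3c(O)c(Cc4c(O)c(C)c(O)c(C(=O)CCC)c4O)c(O)c(C(=O)CCC)c3O)c(O)c(C(=O)CCC)c2O)C1=O | target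

Total step count: 7. Longest linear sequence: 4 steps (4 → 5 → 8 → 10 → 18).

Steps most likely to fail

Step 7. The dianion may also form at the butanoyl methylene and close to the isomeric 2-acetyl-6-ethyl ring, closure onto the hindered ester may stall, or capture of the o-quinone methide may be incomplete in the telescoped mixture. The fallback sets out from 3 and comes back to the route at 16 and then at 18, and it makes ring A by dearomatisation instead of ring closure. Compound 3 would be C-methylated twice at one ring carbon with iodomethane and sodium methoxide in methanol to give 16, which is isolated from its mono- and trimethyl congeners. Compound 17 would be prepared from 10 and 6 as in step 7 and isolated, and 16 and 17 would then be heated with sodium acetate in 1,4-dioxane at 80 °C to give 18. This fallback needs no compound outside the compound list (F0).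

Step 4. A second alkylation (of the product or of both free positions of 3) and exchange of the existing bridge may give mixtures of oligomers. The fallback sets out from 3 and comes back at 10, and it makes the B–C bridge first on a symmetric partner. Compound 3 would be condensed with formaldehyde (0.5 equiv, aqueous KOH, 0 °C) to bis(3-butanoyl-2,4,6-trihydroxyphenyl)methane F1, whose two free positions are equivalent. F1, used in excess, would then be alkylated once by the Mannich base 7 (prepared from 5 and 6 as in step 3 and isolated) in 1,4-dioxane at 90 °C to give 10.

Step 6. O-acylation instead of C-acylation, slow reaction of the α-quaternary acid chloride 14, or retro-Claisen loss of an acyl group on work-up may intervene. The fallback sets out from 2 and comes back at 15, and it attaches the acyl groups to the central carbon in the other order. The lithium enolate of methyl 2,2-dimethyl-3-oxobutanoate F2 (LiN(i-Pr)2, THF, −78 °C; only its methyl group can be deprotonated) would be acylated with 2 to give methyl 2,2-dimethyl-3,5-dioxooctanoate F3. F3 would then be C-acetylated at C-4 with the small electrophile acetyl chloride (MgCl2, pyridine, CH2Cl2) to give 15.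

Further compounds
F0 | step 7 | none | none
F1 | step 4 | bis(3-butanoyl-2,4,6-trihydroxyphenyl)methane | CCCC(=O)c1c(O)cc(O)c(Cc2c(O)cc(O)c(C(=O)CCC)c2O)c1O
F2 | step 6 | methyl 2,2-dimethyl-3-oxobutanoate | COC(=O)C(C)(C)C(C)=O
F3 | step 6 | methyl 2,2-dimethyl-3,5-dioxooctanoate | CCCC(=O)CC(=O)C(C)(C)C(=O)OC
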